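## Retrosynthetic overview

1. Brevipolide G 21 ⇒ hydroxy ketone 16 + TBS‑p‑coumaric acid 19 (Steglich ester, then global desilylation); the arene is bought.
2. 16 ⇒ acyclic keto cis‑epoxide (Z)‑enoate 13. One LiHMDS cascade closes the trans‑cyclopropane (enolate 3‑exo‑tet epoxide opening) and then the dihydropyranone (1,4‑O→O silyl shift, lactonisation).
3. 13 ⇒ cis‑epoxy aldehyde 7 (Brown allylation sets lactone C‑6; silylation, ozonolysis, Still–Gennari olefination).
4. 7 ⇒ Z‑allylic alcohol 5 (Sharpless epoxidation, oxidation) ⇒ heptenone 4 (Z‑selective cross‑metathesis) ⇒ ethyl (S)‑lactate 1.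
5. Ring order: cyclopropane first, lactone immediately after in the same flask (step 11).

Assumption: locants follow the target (pyranone C‑2 to C‑6, carbinol C‑1′, cyclopropane C‑2′/C‑3′, ketone C‑4′, lactate carbon C‑5′); the Ru Z‑selective catalyst and (+)‑Ipc2B(allyl) solution are taken as purchasable.

## Route

Step 1
Reactants: 1 ethyl (S)-lactate
Product: 2 ethyl (2S)-2-(triethylsilyloxy)propanoate
Conditions: TESCl, imidazole, CH2Cl2, 0 °C → rt
Reagents that add atoms: chlorotriethylsilane, CC[Si](CC)(CC)Cl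
Why: Imidazole‑mediated silyl ether formation on a secondary alcohol; the (S) centre is not touched.

Step 2
Reactants: 2 ethyl (2S)-2-(triethylsilyloxy)propanoate
Product: 3 (2S)-N-methoxy-N-methyl-2-(triethylsilyloxy)propanamide
Conditions: MeNH(OMe)·HCl, i‑PrMgCl, THF, −20 → 0 °C
Reagents that add atoms: N,O-dimethylhydroxylamine hydrochloride, CNOC.Cl
Why: Weinreb amide formation from the ester with the chloromagnesium amide, which at −20 °C does not epimerise an α‑silyloxy ester.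

Step 3
Reactants: 3 (2S)-N-methoxy-N-methyl-2-(triethylsilyloxy)propanamide
Product: 4 (2S)-2-(triethylsilyloxy)hept-6-en-3-one
Conditions: but‑3‑enylMgBr, THF, 0 °C; aq. NH4Cl
Reagents that add atoms: but-3-enylmagnesium bromide, C=CCC[Mg]Br
Why: Weinreb ketone synthesis; the chelated tetrahedral adduct stops the Grignard addition at the ketone.

Step 4
Reactants: 4 (2S)-2-(triethylsilyloxy)hept-6-en-3-one
Product: 5 (2S,6Z)-8-hydroxy-2-(triethylsilyloxy)oct-6-en-3-one
Conditions: (Z)-but-2-ene-1,4-diol (3 equiv), Ru catecholthiolate Z‑selective metathesis catalyst (Hoveyda type, 5 mol%), THF, 22 °C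
Reagents that add atoms: (Z)-but-2-ene-1,4-diol, OC/C=C\CO
Why: Kinetically Z‑selective olefin cross‑metathesis of a terminal alkene with cis‑butenediol gives the Z‑allylic alcohol, and the ketone and silyl ether are inert to the Ru carbene.

Step 5
Reactants: 5 (2S,6Z)-8-hydroxy-2-(triethylsilyloxy)oct-6-en-3-one
Product: 6 (2S)-5-[(2S,3R)-3-(hydroxymethyl)oxiran-2-yl]-2-(triethylsilyloxy)pentan-3-one
Conditions: Ti(OiPr)4 (20 mol%), D‑(−)‑DIPT (24 mol%), t‑BuOOH, 4 Å MS, CH2Cl2, −20 °C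
Reagents that add atoms: tert-butyl hydroperoxide, CC(C)(C)OO
Why: Sharpless asymmetric epoxidation; D‑(−)‑tartrate gives the (2R,3S) cis‑epoxy alcohol (allylic alcohol numbering), fixing the future C‑1′ oxygen and the C‑2′ carbon that is inverted in step 11 (about 85–90% ee is typical for Z substrates and is upgraded in step 7).

Step 6
Reactants: 6 (2S)-5-[(2S,3R)-3-(hydroxymethyl)oxiran-2-yl]-2-(triethylsilyloxy)pentan-3-one
Product: 7 (2S,3S)-3-[(4S)-3-oxo-4-(triethylsilyloxy)pentyl]oxirane-2-carbaldehyde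
Conditions: TEMPO (10 mol%), PhI(OAc)2, CH2Cl2, rt
Reagents that add atoms: none
Why: Oxoammonium (TEMPO/BAIB) oxidation takes the primary alcohol to the aldehyde under near‑neutral conditions that leave the cis‑epoxide, ketone and TES ether intact.

Step 7
Reactants: 7 (2S,3S)-3-[(4S)-3-oxo-4-(triethylsilyloxy)pentyl]oxirane-2-carbaldehyde
Product: 9 (2S)-5-[(2S,3R)-3-[(1R)-1-hydroxybut-3-en-1-yl]oxiran-2-yl]-2-(triethylsilyloxy)pentan-3-one, via borinate ester 8 (not isolated)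
Conditions: (+)-Ipc2B(allyl), Et2O, −78 °C; then ethanolamine, rt
Reagents that add atoms: (+)-B-allyldiisopinocampheylborane, C=CCB([C@H]1C[C@H]2C[C@@H]([C@@H]1C)C2(C)C)[C@H]1C[C@H]2C[C@@H]([C@@H]1C)C2(C)C
Why: Brown asymmetric allylboration through a chair Zimmerman–Traxler transition state; the (+)-Ipc2B reagent sets the (R) carbinol (future lactone C‑6, anti to the epoxide oxygen), reacts only with the aldehyde at −78 °C, and turns the minor epoxide enantiomer into a separable diastereomer.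

Step 8
Reactants: 9 (2S)-5-[(2S,3R)-3-[(1R)-1-hydroxybut-3-en-1-yl]oxiran-2-yl]-2-(triethylsilyloxy)pentan-3-one
Product: 10 (2S)-5-[(2S,3S)-3-[(1R)-1-(tert-butyldimethylsilyloxy)but-3-en-1-yl]oxiran-2-yl]-2-(triethylsilyloxy)pentan-3-one
Conditions: TBSCl, imidazole, DMAP (cat.), DMF, rt
Reagents that add atoms: tert-butyldimethylsilyl chloride, CC(C)(C)[Si](C)(C)Cl
Why: Standard silyl ether formation under non‑Lewis‑acidic conditions that spare the epoxide and do not enolise the ketone; this TBS group is the one relayed in step 11.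

Step 9
Reactants: 10 (2S)-5-[(2S,3S)-3-[(1R)-1-(tert-butyldimethylsilyloxy)but-3-en-1-yl]oxiran-2-yl]-2-(triethylsilyloxy)pentan-3-one
Product: 12 (3R)-3-(tert-butyldimethylsilyloxy)-3-[(2S,3S)-3-[(4S)-3-oxo-4-(triethylsilyloxy)pentyl]oxiran-2-yl]propanal, via secondary ozonide 11 (not isolated)
Conditions: O3, CH2Cl2, −78 °C; then PPh3, −78 °C → rt
Reagents that add atoms: ozone, [O-][O+]=O
Why: Ozonolysis with reductive work‑up cleaves the only C=C bond to the aldehyde without touching any stereocentre.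

Step 10
Reactants: 12 (3R)-3-(tert-butyldimethylsilyloxy)-3-[(2S,3S)-3-[(4S)-3-oxo-4-(triethylsilyloxy)pentyl]oxiran-2-yl]propanal
Product: 13 methyl (2Z,5R)-5-(tert-butyldimethylsilyloxy)-5-[(2S,3S)-3-[(4S)-3-oxo-4-(triethylsilyloxy)pentyl]oxiran-2-yl]pent-2-enoate
Conditions: (CF3CH2O)2P(O)CH2CO2Me, KHMDS, 18‑crown‑6, THF, −78 °C
Reagents that add atoms: methyl bis(2,2,2-trifluoroethyl)phosphonoacetate, COC(=O)CP(=O)(OCC(F)(F)F)OCC(F)(F)F
Why: Still–Gennari olefination gives the (Z)-enoate under kinetic control, and the preformed phosphonate anion is too weak a base to enolise the ketone at −78 °C.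

Step 11
Reactants: 13 methyl (2Z,5R)-5-(tert-butyldimethylsilyloxy)-5-[(2S,3S)-3-[(4S)-3-oxo-4-(triethylsilyloxy)pentyl]oxiran-2-yl]pent-2-enoate
Product: 16 (6R)-6-[(S)-(tert-butyldimethylsilyloxy)[(1S,2S)-2-[(2S)-2-hydroxypropanoyl]cyclopropyl]methyl]-5,6-dihydro-2H-pyran-2-one, via lithium cyclopropylcarbinolate 14 (not isolated), via TES-protected lactone 15 (not isolated)
Conditions: LiHMDS (1.05 equiv), THF, −78 → 0 °C; then AcOH/THF/H2O (3:1:1), rt
Reagents that add atoms: none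
Why: Proposed new method: kinetic LiHMDS deprotonation at the unhindered CH2 next to the ketone (not at the OTES‑bearing CH) gives an enolate that opens the cis‑epoxide at its near carbon by 3‑exo‑tet SN2 with inversion, so C‑2′ becomes (S), C‑1′ keeps its oxygen and configuration, and C‑3′ is set trans by the less eclipsed transition state; the C‑1′ alkoxide then takes the neighbouring TBS group (1,4‑O→O silyl shift) and the freed C‑6 alkoxide lactonises onto the (Z)-ester, the closest known reaction types being the Stork epoxy‑nitrile/epoxy‑ester cyclisation and the malonate–epichlorohydrin cyclopropanation–lactonisation cascade, with the acidic work‑up removing only the TES ether.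

Step 12
Reactants: 17 (E)-4-hydroxycinnamic acid (p-coumaric acid)
Product: 19 (E)-3-[4-(tert-butyldimethylsilyloxy)phenyl]prop-2-enoic acid, via bis-TBS coumarate 18 (not isolated)
Conditions: TBSCl (2.2 equiv), imidazole, DMF, rt; then AcOH/THF/H2O, rt
Reagents that add atoms: tert-butyldimethylsilyl chloride, CC(C)(C)[Si](C)(C)Cl
Why: Exhaustive silylation followed by selective hydrolysis of the much more labile silyl ester leaves the aryl TBS ether.

Step 13
Reactants: 16 (6R)-6-[(S)-(tert-butyldimethylsilyloxy)[(1S,2S)-2-[(2S)-2-hydroxypropanoyl]cyclopropyl]methyl]-5,6-dihydro-2H-pyran-2-one; 19 (E)-3-[4-(tert-butyldimethylsilyloxy)phenyl]prop-2-enoic acid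
Product: 20 (2S)-1-[(1S,2S)-2-[(S)-(tert-butyldimethylsilyloxy)[(2R)-6-oxo-3,6-dihydro-2H-pyran-2-yl]methyl]cyclopropyl]-1-oxopropan-2-yl (E)-3-[4-(tert-butyldimethylsilyloxy)phenyl]prop-2-enoate
Conditions: DCC, DMAP (cat.), CH2Cl2, 0 °C → rt
Reagents that add atoms: none
Why: Steglich esterification of the only free hydroxyl (C‑1′ is already silylated by the cascade) with retention at C‑5′; catalytic DMAP at 0 °C limits epimerisation of the α‑acyloxy ketone.

Step 14
Reactants: 20 (2S)-1-[(1S,2S)-2-[(S)-(tert-butyldimethylsilyloxy)[(2R)-6-oxo-3,6-dihydro-2H-pyran-2-yl]methyl]cyclopropyl]-1-oxopropan-2-yl (E)-3-[4-(tert-butyldimethylsilyloxy)phenyl]prop-2-enoate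
Product: 21 brevipolide G
Conditions: HF·pyridine, pyridine, THF, 0 °C → rt
Reagents that add atoms: none
Why: Buffered fluoride desilylation removes the aryl and the secondary TBS ethers without harming the enoate ester, the lactone or the cyclopropyl ketone.

## Compound list

1 | ethyl (S)-lactate | C[C@H](O)C(=O)OCC | starting material
2 | ethyl (2S)-2-(triethylsilyloxy)propanoate | C[C@H](O[Si](CC)(CC)CC)C(=O)OCC | intermediate
3 | (2S)-N-methoxy-N-methyl-2-(triethylsilyloxy)propanamide | C[C@H](O[Si](CC)(CC)CC)C(=O)N(C)OC | intermediate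
4 | (2S)-2-(triethylsilyloxy)hept-6-en-3-one | C[C@H](O[Si](CC)(CC)CC)C(=O)CCC=C | intermediate
5 | (2S,6Z)-8-hydroxy-2-(triethylsilyloxy)oct-6-en-3-one | C[C@H](O[Si](CC)(CC)CC)C(=O)CC/C=C\CO | intermediate
6 | (2S)-5-[(2S,3R)-3-(hydroxymethyl)oxiran-2-yl]-2-(triethylsilyloxy)pentan-3-one | C[C@H](O[Si](CC)(CC)CC)C(=O)CC[C@@H]1O[C@@H]1CO | intermediate
7 | (2S,3S)-3-[(4S)-3-oxo-4-(triethylsilyloxy)pentyl]oxirane-2-carbaldehyde | C[C@H](O[Si](CC)(CC)CC)C(=O)CC[C@@H]1O[C@@H]1C=O | intermediate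
8 | O-diisopinocampheylborinate ester of 9 | C[C@H](O[Si](CC)(CC)CC)C(=O)CC[C@@H]1O[C@@H]1[C@H](OB([C@H]2C[C@H]3C[C@@H]([C@@H]2C)C3(C)C)[C@H]2C[C@H]3C[C@@H]([C@@H]2C)C3(C)C)CC=C | intermediate
9 | (2S)-5-[(2S,3R)-3-[(1R)-1-hydroxybut-3-en-1-yl]oxiran-2-yl]-2-(triethylsilyloxy)pentan-3-one | C[C@H](O[Si](CC)(CC)CC)C(=O)CC[C@@H]1O[C@@H]1[C@H](O)CC=C | intermediate
10 | (2S)-5-[(2S,3S)-3-[(1R)-1-(tert-butyldimethylsilyloxy)but-3-en-1-yl]oxiran-2-yl]-2-(triethylsilyloxy)pentan-3-one | C[C@H](O[Si](CC)(CC)CC)C(=O)CC[C@@H]1O[C@@H]1[C@H](O[Si](C)(C)C(C)(C)C)CC=C | intermediate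
11 | secondary ozonide of 10, (2S)-5-[(2S,3S)-3-[(1R)-1-(tert-butyldimethylsilyloxy)-2-(1,2,4-trioxolan-3-yl)ethyl]oxiran-2-yl]-2-(triethylsilyloxy)pentan-3-one (both epimers at the trioxolane carbon) | C[C@H](O[Si](CC)(CC)CC)C(=O)CC[C@@H]1O[C@@H]1[C@H](O[Si](C)(C)C(C)(C)C)CC1OCOO1 | intermediate
12 | (3R)-3-(tert-butyldimethylsilyloxy)-3-[(2S,3S)-3-[(4S)-3-oxo-4-(triethylsilyloxy)pentyl]oxiran-2-yl]propanal | C[C@H](O[Si](CC)(CC)CC)C(=O)CC[C@@H]1O[C@@H]1[C@H](O[Si](C)(C)C(C)(C)C)CC=O | intermediate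
13 | methyl (2Z,5R)-5-(tert-butyldimethylsilyloxy)-5-[(2S,3S)-3-[(4S)-3-oxo-4-(triethylsilyloxy)pentyl]oxiran-2-yl]pent-2-enoate | C[C@H](O[Si](CC)(CC)CC)C(=O)CC[C@@H]1O[C@@H]1[C@H](O[Si](C)(C)C(C)(C)C)C/C=C\C(=O)OC | intermediate
14 | lithium alkoxide of methyl (2Z,5R,6S)-5-(tert-butyldimethylsilyloxy)-6-hydroxy-6-[(1S,2S)-2-[(2S)-2-(triethylsilyloxy)propanoyl]cyclopropyl]hex-2-enoate | [Li+].C[C@H](O[Si](CC)(CC)CC)C(=O)[C@H]1C[C@@H]1[C@H]([O-])[C@H](O[Si](C)(C)C(C)(C)C)C/C=C\C(=O)OC | intermediate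
15 | (6R)-6-[(S)-(tert-butyldimethylsilyloxy)[(1S,2S)-2-[(2S)-2-(triethylsilyloxy)propanoyl]cyclopropyl]methyl]-5,6-dihydro-2H-pyran-2-one | C[C@H](O[Si](CC)(CC)CC)C(=O)[C@H]1C[C@@H]1[C@H](O[Si](C)(C)C(C)(C)C)[C@H]1CC=CC(=O)O1 | intermediate
16 | (6R)-6-[(S)-(tert-butyldimethylsilyloxy)[(1S,2S)-2-[(2S)-2-hydroxypropanoyl]cyclopropyl]methyl]-5,6-dihydro-2H-pyran-2-one | C[C@H](O)C(=O)[C@H]1C[C@@H]1[C@H](O[Si](C)(C)C(C)(C)C)[C@H]1CC=CC(=O)O1 | intermediate
17 | (E)-4-hydroxycinnamic acid (p-coumaric acid) | OC(=O)/C=C/c1ccc(O)cc1 | starting material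
18 | tert-butyldimethylsilyl (E)-3-[4-(tert-butyldimethylsilyloxy)phenyl]prop-2-enoate | CC(C)(C)[Si](C)(C)OC(=O)/C=C/c1ccc(O[Si](C)(C)C(C)(C)C)cc1 | intermediate
19 | (E)-3-[4-(tert-butyldimethylsilyloxy)phenyl]prop-2-enoic acid | OC(=O)/C=C/c1ccc(O[Si](C)(C)C(C)(C)C)cc1 | intermediate
20 | (2S)-1-[(1S,2S)-2-[(S)-(tert-butyldimethylsilyloxy)[(2R)-6-oxo-3,6-dihydro-2H-pyran-2-yl]methyl]cyclopropyl]-1-oxopropan-2-yl (E)-3-[4-(tert-butyldimethylsilyloxy)phenyl]prop-2-enoate | C[C@H](OC(=O)/C=C/c1ccc(O[Si](C)(C)C(C)(C)C)cc1)C(=O)[C@H]1C[C@@H]1[C@H](O[Si](C)(C)C(C)(C)C)[C@H]1CC=CC(=O)O1 | intermediate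
21 | brevipolide G | C[C@H](OC(=O)/C=C/c1ccc(O)cc1)C(=O)[C@H]1C[C@@H]1[C@H](O)[C@H]1CC=CC(=O)O1 | target

## Step count and risks

Total steps: 14. Longest linear sequence: 13 (steps 1–11, 13, 14); step 12 is a one‑step side branch.

**Step 11 (cascade).** The enolate may O‑alkylate; the C‑1′ alkoxide may add to the enoate or close a seven‑membered lactone instead of relaying the silyl group; the LiOMe released may epimerise C‑5′ or attack the new lactone. The fallback makes the two rings separately. It sets out from 9 and comes back to the route at 15. Acylation of 9 with acryloyl chloride (Et3N, DMAP, CH2Cl2, 0 °C) gives the acrylate ester F1. Ring‑closing metathesis (Grubbs II, CH2Cl2, 40 °C) gives the epoxy dihydropyranone F2. LiHMDS (THF, −78 → 0 °C) then only has to do the 3‑exo‑tet epoxide opening, giving the cyclopropyl carbinol lactone F3. Silylation (TBSOTf, 2,6‑lutidine, −78 °C) gives 15, and the AcOH/THF/H2O treatment of step 11 gives 16.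

**Step 4 (Z‑selective cross‑metathesis).** It depends on a sensitive specialised catalyst, and any E isomer would end up as the wrong C‑1′/C‑2′ relationship. The fallback builds the Z alkene by olefination and coupling. It sets out from 4 and comes back at 5. Ozonolysis (O3; PPh3) gives the keto aldehyde F4. Stork–Zhao olefination (Ph3P=CHI, NaHMDS, THF/DMPU, −78 °C) gives the (Z)-vinyl iodide F5. Stille coupling with Bu3SnCH2OH (Pd(PPh3)4, dioxane, 80 °C) gives 5 with retention of the Z geometry.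

**Step 7 (allylboration of the labile cis‑epoxy aldehyde).** The required sense may be the mismatched pairing with the aldehyde's own facial bias, which would lower the diastereoselectivity. The fallback installs the opposite carbinol configuration and inverts it. It sets out from 7 and comes back at 9. The enantiomeric reagent (−)-Ipc2B(allyl) (Et2O, −78 °C; ethanolamine) gives the (1S)-carbinol epimer F6. Mitsunobu inversion (4‑nitrobenzoic acid, PPh3, DIAD, THF, 0 °C) gives the inverted 4‑nitrobenzoate F7. Mild methanolysis (K2CO3, MeOH, 0 °C) gives 9.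

## Further compounds

F1 | step 11 | (1R)-1-[(2S,3S)-3-[(4S)-3-oxo-4-(triethylsilyloxy)pentyl]oxiran-2-yl]but-3-en-1-yl prop-2-enoate | C[C@H](O[Si](CC)(CC)CC)C(=O)CC[C@@H]1O[C@@H]1[C@H](OC(=O)C=C)CC=C
F2 | step 11 | (6R)-6-[(2S,3S)-3-[(4S)-3-oxo-4-(triethylsilyloxy)pentyl]oxiran-2-yl]-5,6-dihydro-2H-pyran-2-one | C[C@H](O[Si](CC)(CC)CC)C(=O)CC[C@@H]1O[C@@H]1[C@H]1CC=CC(=O)O1
F3 | step 11 | (6R)-6-[(S)-hydroxy[(1S,2S)-2-[(2S)-2-(triethylsilyloxy)propanoyl]cyclopropyl]methyl]-5,6-dihydro-2H-pyran-2-one | C[C@H](O[Si](CC)(CC)CC)C(=O)[C@H]1C[C@@H]1[C@H](O)[C@H]1CC=CC(=O)O1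
F4 | step 4 | (5S)-4-oxo-5-(triethylsilyloxy)hexanal | C[C@H](O[Si](CC)(CC)CC)C(=O)CCC=O
F5 | step 4 | (2S,6Z)-7-iodo-2-(triethylsilyloxy)hept-6-en-3-one | C[C@H](O[Si](CC)(CC)CC)C(=O)CC/C=C\I
F6 | step 7 | (2S)-5-[(2S,3R)-3-[(1S)-1-hydroxybut-3-en-1-yl]oxiran-2-yl]-2-(triethylsilyloxy)pentan-3-one | C[C@H](O[Si](CC)(CC)CC)C(=O)CC[C@@H]1O[C@@H]1[C@@H](O)CC=C
F7 | step 7 | (1R)-1-[(2S,3S)-3-[(4S)-3-oxo-4-(triethylsilyloxy)pentyl]oxiran-2-yl]but-3-en-1-yl 4-nitrobenzoate | C[C@H](O[Si](CC)(CC)CC)C(=O)CC[C@@H]1O[C@@H]1[C@H](OC(=O)c1ccc(cc1)[N+](=O)[O-])CC=C
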